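The 1,4-dioxane ring (O1–C2–C3–O4–C4a–C8a) is made one atom short, as the 1,3-dioxole of a pyrogallol benzylidene acetal (O1–C3–O4). The route exploits that C2, its CH2OH carbon and the adjacent 8-OH form a latent aryl diazoacetate. The precursor is a 2-aryl-1,3-benzodioxole carrying O8–CO–CHN2. A rhodium carbene is delivered to O1 only; a [1,2]-Stevens shift of the acetal carbon inserts the carbene carbon into O1–C3, which expands dioxole to dioxane, forms C2–C3 and closes an O8 lactone in one operation. Reduction unveils CH2OH and 8-OH. Base equilibration sets the trans relationship; a lipase resolution selects the (2S,3S) enantiomer.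

Key step: step 4

Remarks
- Locants are those of the 2,3-dihydro-1,4-benzodioxin core of the target: O1, C2 (bears CH2OH), C3 (bears the aryl group), O4, C4a, C6 (propenal), C8 (OH), C8a; earlier intermediates are described with the same future locants.
- Assumption: Candida antarctica lipase B is taken to acylate the CH2OH group of the (2S,3S)-enantiomer faster than that of the (2R,3R)-enantiomer; if the opposite sense is found, the alcohol left unreacted in step 7 is the target and step 8 falls away.
- Compounds 5, 7 and 8 are racemic at the acetal carbon (no descriptor drawn); racemates 9–12 are drawn as the enantiomer that leads to the target.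

Step 1
Reactants: 1 3,4,5-trihydroxybenzaldehyde; 2 methyl (triphenylphosphoranylidene)acetate
Product: 3 methyl (E)-3-(3,4,5-trihydroxyphenyl)prop-2-enoate
Conditions: 2 (1.2 equiv), degassed H2O, 90 °C, argon
Reagents that add atoms: none
Why: Wittig olefination with a stabilised ylide should give the E-cinnamate and tolerates free phenols, while argon protects the pyrogallol from autoxidation.

Step 2
Reactants: 3 methyl (E)-3-(3,4,5-trihydroxyphenyl)prop-2-enoate; 4 3,4,5-trimethoxybenzaldehyde dimethyl acetal
Product: 5 rac-methyl (E)-3-[7-hydroxy-2-(3,4,5-trimethoxyphenyl)-1,3-benzodioxol-5-yl]prop-2-enoate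
Conditions: CSA (5 mol %), MeCN–toluene, 80 °C, 4 Å MS (removal of MeOH)
Reagents that add atoms: none
Why: Acid-catalysed transacetalisation should close the five-membered benzylidene acetal on two adjacent phenols; the two possible OH pairs are equivalent by symmetry, so one constitution forms, with the acetal carbon as a racemic stereocentre.

Step 3
Reactants: 5 rac-methyl (E)-3-[7-hydroxy-2-(3,4,5-trimethoxyphenyl)-1,3-benzodioxol-5-yl]prop-2-enoate; 6 succinimidyl diazoacetate
Product: 7 rac-methyl (E)-3-[7-(2-diazoacetoxy)-2-(3,4,5-trimethoxyphenyl)-1,3-benzodioxol-5-yl]prop-2-enoate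
Conditions: Et3N (1.2 equiv), CH2Cl2, 0 °C to rt, exclusion of light
Reagents that add atoms: none
Why: Acyl transfer from the N-hydroxysuccinimide active ester to the only free phenol (diazoacetylation) runs under mild base, which the acid-labile acetal and the diazo group should both survive.

Step 4
Reactants: 7 rac-methyl (E)-3-[7-(2-diazoacetoxy)-2-(3,4,5-trimethoxyphenyl)-1,3-benzodioxol-5-yl]prop-2-enoate
Product: 10 rac-trans-lactone (2R*,3S*), via oxonium ylide 8 (not isolated), via cis-lactone 9 (not isolated)
Conditions: Rh2(OAc)4 (1 mol %), CH2Cl2, 40 °C, slow addition of 7 at high dilution; then DBU (10 mol %), rt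
Reagents that add atoms: none
Why: Rh2(OAc)4 converts the diazoacetate into an electrophilic rhodium carbene, which is captured by the in-plane lone pair of O1 to give the six-membered cyclic oxonium ylide 8; cleavage of the O1–C(acetal) bond releases the benzylic, α-oxygenated acetal carbon, which recombines at the ylide carbon ([1,2]-Stevens shift), so the carbene carbon is inserted into O1–C3 and the 1,3-dioxole becomes the 1,4-dioxane. The closest known reaction type is the Rh(II)-catalysed oxonium ylide formation and [1,2]-Stevens ring expansion of cyclic acetals that carry a tethered diazoacetate. The lactone ring closes by C–O bond formation between the carbene carbon and O1 (six-membered ylide formation), and the dioxane ring closes by the 1,2-shift itself, the recombination that forms C2–C3 (ring expansion 5 to 6). C3 (migrating acetal carbon) and C2 (ylide carbon) arise as a racemic pair whose relative configuration is under thermodynamic control: DBU epimerises C2, which is α to the lactone carbonyl, so that cis-lactone 9 should converge on the trans-lactone with the aryl group pseudo-equatorial, and the absolute configuration is selected later in steps 7 and 8. The step needs chemoselectivity for ylide formation at O1 over O4 and over attack on the arene: the ester tether from O8 reaches O1 through a six-membered ring but O4 only through a strained seven-membered one, and the moderately electrophilic acetate catalyst with slow addition should disfavour aromatic substitution and carbene dimerisation.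

Step 5
Reactants: 10 rac-trans-lactone (2R*,3S*)
Product: 11 rac-(E)-3-[(2S*,3S*)-8-hydroxy-2-(hydroxymethyl)-3-(3,4,5-trimethoxyphenyl)-2,3-dihydro-1,4-benzodioxin-6-yl]prop-2-en-1-ol
Conditions: DIBAL-H (7 equiv), CH2Cl2–THF, −78 to 0 °C; aq. Rochelle salt
Reagents that add atoms: none
Why: Exhaustive DIBAL-H reduction should take the aryl lactone to CH2OH plus the free 8-phenol and the conjugated methyl ester to the allylic alcohol by 1,2-reduction, under non-basic conditions that leave C2 and C3 untouched.

Step 6
Reactants: 11 rac-(E)-3-[(2S*,3S*)-8-hydroxy-2-(hydroxymethyl)-3-(3,4,5-trimethoxyphenyl)-2,3-dihydro-1,4-benzodioxin-6-yl]prop-2-en-1-ol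
Product: 12 rac-(E)-3-[(2S*,3S*)-8-hydroxy-2-(hydroxymethyl)-3-(3,4,5-trimethoxyphenyl)-2,3-dihydro-1,4-benzodioxin-6-yl]prop-2-enal
Conditions: activated MnO2 (15 equiv), EtOAc, rt
Reagents that add atoms: none
Why: Allylic oxidation with activated MnO2 should convert the cinnamyl alcohol chemoselectively into the (E)-enal and leave the saturated primary alcohol alone.

Step 7
Reactants: 12 rac-(E)-3-[(2S*,3S*)-8-hydroxy-2-(hydroxymethyl)-3-(3,4,5-trimethoxyphenyl)-2,3-dihydro-1,4-benzodioxin-6-yl]prop-2-enal
Product: 13 [(2S,3S)-8-hydroxy-6-[(E)-3-oxoprop-1-enyl]-3-(3,4,5-trimethoxyphenyl)-2,3-dihydro-1,4-benzodioxin-2-yl]methyl acetate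
Conditions: Novozym 435 (immobilised Candida antarctica lipase B), vinyl acetate (5 equiv), MTBE–acetone, 30 °C, stopped below half conversion; chromatographic separation from the unreacted alcohol
Reagents that add atoms: vinyl acetate, C=COC(C)=O
Why: Lipase-catalysed kinetic resolution by enantioselective transesterification: the enzyme's acyl-transfer site distinguishes the C2 configuration next to CH2OH, so the (2S,3S)-alcohol should be acetylated while the (2R,3R)-alcohol stays behind, which selects the absolute configuration.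

Step 8
Reactants: 13 [(2S,3S)-8-hydroxy-6-[(E)-3-oxoprop-1-enyl]-3-(3,4,5-trimethoxyphenyl)-2,3-dihydro-1,4-benzodioxin-2-yl]methyl acetate
Product: 14 (E)-3-[(2S,3S)-8-hydroxy-2-(hydroxymethyl)-3-(3,4,5-trimethoxyphenyl)-2,3-dihydro-1,4-benzodioxin-6-yl]prop-2-enal
Conditions: Novozym 435, butan-1-ol (10 equiv), MTBE, 40 °C
Reagents that add atoms: none
Why: Enzymatic alcoholysis removes the acetate under neutral conditions that spare the enal and the phenol, and the same enantiopreference in the reverse direction should raise the enantiomeric purity once more (double kinetic resolution).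

Compound list
1 | 3,4,5-trihydroxybenzaldehyde | O=Cc1cc(O)c(O)c(O)c1 | starting material
2 | methyl (triphenylphosphoranylidene)acetate | COC(=O)C=P(c1ccccc1)(c1ccccc1)c1ccccc1 | starting material
3 | methyl (E)-3-(3,4,5-trihydroxyphenyl)prop-2-enoate | COC(=O)/C=C/c1cc(O)c(O)c(O)c1 | intermediate
4 | 3,4,5-trimethoxybenzaldehyde dimethyl acetal [5-(dimethoxymethyl)-1,2,3-trimethoxybenzene] | COC(OC)c1cc(OC)c(OC)c(OC)c1 | starting material
5 | rac-methyl (E)-3-[7-hydroxy-2-(3,4,5-trimethoxyphenyl)-1,3-benzodioxol-5-yl]prop-2-enoate | COC(=O)/C=C/c1cc(O)c2OC(c3cc(OC)c(OC)c(OC)c3)Oc2c1 | intermediate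
6 | succinimidyl diazoacetate (2,5-dioxopyrrolidin-1-yl 2-diazoacetate) | [N-]=[N+]=CC(=O)ON1C(=O)CCC1=O | starting material
7 | rac-methyl (E)-3-[7-(2-diazoacetoxy)-2-(3,4,5-trimethoxyphenyl)-1,3-benzodioxol-5-yl]prop-2-enoate | COC(=O)/C=C/c1cc(OC(=O)C=[N+]=[N-])c2OC(c3cc(OC)c(OC)c(OC)c3)Oc2c1 | intermediate
8 | cyclic oxonium ylide: O1 of the benzodioxole bonded to the ester α-carbanion, six-membered ring O1–CH(−)–C(=O)–O8–C8–C8a, O1 positively charged (not isolated) | COC(=O)/C=C/c1cc2OC(=O)[CH-][O+]3c2c(c1)OC3c1cc(OC)c(OC)c(OC)c1 | intermediate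
9 | rac-cis-lactone (2S*,3S*): C2 epimer of 10, H2 and H3 cis (not isolated) | COC(=O)/C=C/c1cc2O[C@@H](c3cc(OC)c(OC)c(OC)c3)[C@@H]3Oc2c(c1)OC3=O | intermediate
10 | rac-trans-lactone (2R*,3S*): δ-lactone of 8-hydroxy-6-[(E)-3-methoxy-3-oxoprop-1-enyl]-3-(3,4,5-trimethoxyphenyl)-2,3-dihydro-1,4-benzodioxine-2-carboxylic acid, carboxyl closed onto O8, H2 and H3 trans | COC(=O)/C=C/c1cc2O[C@@H](c3cc(OC)c(OC)c(OC)c3)[C@H]3Oc2c(c1)OC3=O | intermediate
11 | rac-(E)-3-[(2S*,3S*)-8-hydroxy-2-(hydroxymethyl)-3-(3,4,5-trimethoxyphenyl)-2,3-dihydro-1,4-benzodioxin-6-yl]prop-2-en-1-ol | COc1cc([C@@H]2Oc3cc(/C=C/CO)cc(O)c3O[C@H]2CO)cc(OC)c1OC | intermediate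
12 | rac-(E)-3-[(2S*,3S*)-8-hydroxy-2-(hydroxymethyl)-3-(3,4,5-trimethoxyphenyl)-2,3-dihydro-1,4-benzodioxin-6-yl]prop-2-enal (racemate of the target) | COc1cc([C@@H]2Oc3cc(/C=C/C=O)cc(O)c3O[C@H]2CO)cc(OC)c1OC | intermediate
13 | [(2S,3S)-8-hydroxy-6-[(E)-3-oxoprop-1-enyl]-3-(3,4,5-trimethoxyphenyl)-2,3-dihydro-1,4-benzodioxin-2-yl]methyl acetate | COc1cc([C@@H]2Oc3cc(/C=C/C=O)cc(O)c3O[C@H]2COC(C)=O)cc(OC)c1OC | intermediate
14 | (E)-3-[(2S,3S)-8-hydroxy-2-(hydroxymethyl)-3-(3,4,5-trimethoxyphenyl)-2,3-dihydro-1,4-benzodioxin-6-yl]prop-2-enal | COc1cc([C@@H]2Oc3cc(/C=C/C=O)cc(O)c3O[C@H]2CO)cc(OC)c1OC | target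

Total step count: 8
Longest linear sequence: 8 steps (1 → 3 → 5 → 7 → 10 → 11 → 12 → 13 → 14)

Steps most likely to fail

Step 4. The carbene may be diverted before it reaches O1, by electrophilic attack on the ring carbon ortho to the ester oxygen or by dimerisation, because the aryl ester must rotate into its less populated s-cis conformer for ylide formation. The fallback replaces the carbene by a polar alkylation–fragmentation–recombination and sets out from 5. Acylation with bromoacetyl bromide and pyridine in CH2Cl2 at 0 °C would give rac-methyl (E)-3-[7-(2-bromoacetoxy)-2-(3,4,5-trimethoxyphenyl)-1,3-benzodioxol-5-yl]prop-2-enoate F1. AgOTf with 2,6-di-tert-butyl-4-methylpyridine in CH2Cl2 should then trigger intramolecular O-alkylation of O1 (acetal-oxygen participation, six-membered oxonium ion), whose fragmentation gives the lactone-tethered oxocarbenium triflate F2. Enolisation of the new lactone with TMSOTf and Et3N closes the C2–C3 bond by a Mukaiyama-type addition to the oxocarbenium ion. DBU equilibration as in step 4 brings the material back to the route at 10.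

Step 7. The lipase may discriminate the two enantiomers insufficiently, or acylate too slowly, so that no clean separation results. The fallback uses covalent diastereomers in place of the enzyme and sets out from 12. Acylation of both hydroxyl groups with (1S)-camphanic chloride (2.5 equiv), Et3N and DMAP in CH2Cl2 would give the (2S,3S)-bis[(1S,4R)-camphanate] F3 and the (2R,3R)-bis[(1S,4R)-camphanate] F4, which are separated by crystallisation or chromatography. Methanolysis of F3 with K2CO3 in MeOH at 0 °C returns to the route at 14, so steps 7 and 8 are both replaced.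

Step 2. Ring closure may stop at open mixed acetals, the pyrogallol may degrade oxidatively, or the electron-rich acetal may hydrolyse on isolation. The fallback forms the acetal oxidatively and sets out from 3. Selective alkylation of the most acidic 4-OH (para to the acrylate) with 3,4,5-trimethoxybenzyl chloride and Li2CO3 in DMF at 40 °C would give methyl (E)-3-[3,5-dihydroxy-4-[(3,4,5-trimethoxyphenyl)methoxy]phenyl]prop-2-enoate F5. DDQ (1.1 equiv) in dry CH2Cl2 with 4 Å MS at 0 °C should abstract a benzylic hydride, and the flanking phenol traps the oxocarbenium ion, which returns to the route at 5.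

Further compounds
F1 | step 4 | rac-methyl (E)-3-[7-(2-bromoacetoxy)-2-(3,4,5-trimethoxyphenyl)-1,3-benzodioxol-5-yl]prop-2-enoate | COC(=O)/C=C/c1cc(OC(=O)CBr)c2OC(c3cc(OC)c(OC)c(OC)c3)Oc2c1
F2 | step 4 | lactone-tethered oxocarbenium triflate: 1,4-benzodioxin-2(3H)-one fused at O1/O8 with O4 as aryl(3,4,5-trimethoxybenzylidene)oxonium (not isolated) | COC(=O)/C=C/c1cc([O+]=Cc3cc(OC)c(OC)c(OC)c3)c2OCC(=O)Oc2c1.[O-]S(=O)(=O)C(F)(F)F
F3 | step 7 | (2S,3S)-bis[(1S,4R)-camphanate] of 14 (esters at O8 and at the CH2OH oxygen) | COc1cc([C@@H]2Oc3cc(/C=C/C=O)cc(OC(=O)[C@@]45CC[C@@](C)(C(=O)O4)C5(C)C)c3O[C@H]2COC(=O)[C@@]67CC[C@@](C)(C(=O)O6)C7(C)C)cc(OC)c1OC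
F4 | step 7 | (2R,3R)-bis[(1S,4R)-camphanate] (diastereomer of F3) | COc1cc([C@H]2Oc3cc(/C=C/C=O)cc(OC(=O)[C@@]45CC[C@@](C)(C(=O)O4)C5(C)C)c3O[C@@H]2COC(=O)[C@@]67CC[C@@](C)(C(=O)O6)C7(C)C)cc(OC)c1OC
F5 | step 2 | methyl (E)-3-[3,5-dihydroxy-4-[(3,4,5-trimethoxyphenyl)methoxy]phenyl]prop-2-enoate | COC(=O)/C=C/c1cc(O)c(OCc2cc(OC)c(OC)c(OC)c2)c(O)c1
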